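**Retrosynthetic overview**
1. Side-chain lactone last: C3–C18 by Friedel–Crafts acylation of the pyrrole with (S)-methylsuccinic anhydride, then C18 by catalyst-controlled ketone reduction and lactonisation.
2. Lactone D: 13-methyl by convex-face hydrogenation of the α-methylene lactone; C11–O by reduction of a C11 ketone (carried as NO2) and closure onto the C14 ester.
3. Ring C: asymmetric [4+2] forming C9–C10 and C11–C12 between a pyrrole-2,3-quinodimethane (trienamine of enal 10) and (E)-1-nitrobut-1-ene. Enabling feature: ring C is a cyclohexene whose only C=C is the pyrrole C9a=C1 bond, flanked by sp3 C9 and C12, and C12 carries the C13–C14 arm, which at the aldehyde level is the handle for the trienamine.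
4. Ring order: azepine B (from a caprolactam imidate) → pyrrole A (Hantzsch-type) → ring C (key step) → lactone D → side-chain lactone.

Key step: step 9

Remark (locants): Stemona numbering is used throughout. Pyrrole: C1 (β, fused to ring C), C2, C3 (α), N4, C9a. Azepine: C5–C9. Ring C: C9, C10 (Et), C11 (O), C12, C1, C9a. Lactone D: C11, C12, C13 (Me), C14 (C=O), O. Side chain: C18 (CH–O), C19, C20 (Me), C21 (C=O).
Remark (assumption): the nitroalkene is assumed to add to the face of the trienamine away from the CPh2OSiMe3 group, which predicts 9R from the (R)-amine; (R,R)-TsDPEN is assigned for 18R by analogy with aryl alkyl ketones; the mirror-image catalyst is used if either sense proves opposite.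

**Route**

Step 1
Reactants: 1 7-methoxy-3,4,5,6-tetrahydro-2H-azepine (O-methylcaprolactim); 2 2,2-dimethyl-1,3-dioxane-4,6-dione (Meldrum's acid)
Product: 3 5-(azepan-2-ylidene)-2,2-dimethyl-1,3-dioxane-4,6-dione
Conditions: Et3N (0.2 equiv), CHCl3, reflux
Reagents that add atoms: none
Why: Addition–elimination of the C–H acid on the lactim ether (loss of MeOH) is the standard entry to cyclic enaminones from five- to seven-membered imidates.

Step 2
Reactants: 3 5-(azepan-2-ylidene)-2,2-dimethyl-1,3-dioxane-4,6-dione
Product: 4 ethyl (2Z)-2-(azepan-2-ylidene)acetate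
Conditions: NaOEt (1.1 equiv), EtOH, reflux
Reagents that add atoms: ethanol, CCO
Why: Ethanolysis of the dioxanedione followed by decarboxylation should give the N–H···O=C hydrogen-bonded (Z)-β-enamino ester.

Step 3
Reactants: 4 ethyl (2Z)-2-(azepan-2-ylidene)acetate; 5 chloroacetaldehyde (50 wt % in water)
Product: 6 ethyl 6,7,8,9-tetrahydro-5H-pyrrolo[1,2-a]azepine-1-carboxylate
Conditions: NaHCO3 (2 equiv), EtOH/H2O, 70 °C
Reagents that add atoms: none
Why: Hantzsch-type pyrrole annulation: the enamine carbon and nitrogen are bridged by the two carbons of 5 and water loss aromatises, so the ester ends at C1 next to C9a and C2 and C3 are CH whichever carbon reacts first.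

Step 4
Reactants: 6 ethyl 6,7,8,9-tetrahydro-5H-pyrrolo[1,2-a]azepine-1-carboxylate
Product: 7 (6,7,8,9-tetrahydro-5H-pyrrolo[1,2-a]azepin-1-yl)methanol
Conditions: LiAlH4 (1.2 equiv), THF, 0 °C to rt; aqueous NaOH work-up
Reagents that add atoms: none
Why: Hydride reduction of the vinylogous carbamate ester to the pyrrol-3-ylmethanol, which is kept base-washed and used directly.

Step 5
Reactants: 7 (6,7,8,9-tetrahydro-5H-pyrrolo[1,2-a]azepin-1-yl)methanol
Product: 8 6,7,8,9-tetrahydro-5H-pyrrolo[1,2-a]azepine-1-carbaldehyde
Conditions: activated MnO2 (10 equiv), CH2Cl2, rt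
Reagents that add atoms: none
Why: MnO2 oxidises the activated heteroaryl carbinol selectively and leaves the pyrrole untouched.

Step 6
Reactants: 8 6,7,8,9-tetrahydro-5H-pyrrolo[1,2-a]azepine-1-carbaldehyde; 9 (triphenylphosphoranylidene)acetaldehyde
Product: 10 (2E)-3-(6,7,8,9-tetrahydro-5H-pyrrolo[1,2-a]azepin-1-yl)prop-2-enal
Conditions: toluene, 90 °C
Reagents that add atoms: none
Why: Wittig reaction with the stabilised formyl ylide should give the (E)-enal, the two-carbon arm that later becomes C13–C14.

Step 7
Reactants: 11 propanal; 12 nitromethane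
Product: 13 1-nitrobutan-2-ol (racemic)
Conditions: KOt-Bu (5 mol %), t-BuOH/THF, 0 °C
Reagents that add atoms: none
Why: Henry (nitroaldol) addition; the carbinol centre is removed in the next step.

Step 8
Reactants: 13 1-nitrobutan-2-ol
Product: 15 (E)-1-nitrobut-1-ene, via 1-nitrobutan-2-yl methanesulfonate 14 (not isolated)
Conditions: MsCl (1.1 equiv), Et3N (2.2 equiv), CH2Cl2, −10 to 0 °C
Reagents that add atoms: none
Why: Mesylation and E1cB elimination give the conjugated nitroalkene as the E isomer.

Step 9
Reactants: 10 (2E)-3-(6,7,8,9-tetrahydro-5H-pyrrolo[1,2-a]azepin-1-yl)prop-2-enal; 15 (E)-1-nitrobut-1-ene (2 equiv)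
Product: 17 (9R,10S,11R,12R)-nitro aldehyde (ring C closed; 10-ethyl; 11-nitro; 12-CH2CHO), via trienamine 16 (not isolated)
Conditions: (R)-2-[diphenyl(trimethylsilyloxy)methyl]pyrrolidine (20 mol %), PhCO2H (20 mol %), toluene, 40 °C
Reagents that add atoms: none
Why: Condensation of 10 with the amine (water set free) and loss of a C9 proton give trienamine 16, an electron-rich pyrrole-2,3-quinodimethane (diene C9=C9a–C1=C12), which adds 15 in an asynchronous [4+2] in which C9 bonds to the nitroalkene β-carbon C10 and C11 bonds to C12; the pyrrole is thereby re-aromatised and the water of condensation hydrolyses the product enamine, returning the amine. The closest known reaction type is the aminocatalytic Diels–Alder reaction of in situ generated indole-, pyrrole- and furan-2,3-quinodimethanes with nitroolefins. Ring C is closed by intermolecular suprafacial [4+2] cycloaddition, the six-membered carbocycle arising from C9–C10 and C11–C12 in one operation. C9 is set by the catalyst, whose CPh2OSiMe3 group shields one face of the planar trienamine; the 9,12-cis relation follows from the out,out geometry of the diene termini, the 10,11-trans relation from the E-alkene and the 9,10-cis relation from the exo orientation of the nitro group, but C10, C11 and C12 are re-set in steps 11 and 12 and only C9 must survive. The step needs ε,β-regioselectivity and the ortho-type orientation, secured by the large HOMO coefficient at C9 and the polarisation of the nitroalkene, and facial selectivity, secured by the catalyst, while the azepine ring holds C8 on the outside of the diene terminus.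

Step 10
Reactants: 17 (9R,10S,11R,12R)-nitro aldehyde
Product: 18 (9R,10S,11R,12R)-nitro methyl ester (12-CH2CO2Me)
Conditions: 1,4-dimethyl-1,2,4-triazolium iodide (15 mol %), DBU (1.1 equiv), MeOH (5 equiv), MnO2 (5 equiv), CH2Cl2, rt
Reagents that add atoms: methanol, CO
Why: Carbene-catalysed oxidative esterification of an unactivated aldehyde with MnO2 as terminal oxidant, chosen because chlorite or hypochlorite oxidants would attack the electron-rich trialkylpyrrole.

Step 11
Reactants: 18 (9R,10S,11R,12R)-nitro methyl ester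
Product: 21 (9R,10R,12S)-keto ester (C11 ketone; 9,10-trans; 10,12-cis), via sodium nitronate 19 (not isolated), via kinetic ketone 20 (not isolated)
Conditions: NaOMe (1.1 equiv), MeOH, 0 °C; then aq. TiCl3 (4.5 equiv), NH4OAc buffer (pH about 6), THF, rt; extractive work-up; then DBU (0.3 equiv), CH2Cl2, rt
Reagents that add atoms: water, O
Why: Nef reaction in its reductive form (nitronate reduced by trivalent titanium to the imine, hydrolysed at near-neutral pH), after which C10 and C12, now both α to the ketone, should equilibrate to the isomer with C8, ethyl and the C13 arm all (pseudo)equatorial.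

Step 12
Reactants: 21 (9R,10R,12S)-keto ester
Product: 23 (9R,10R,11R,12S)-lactone (ring D closed; C13 still a CH2 group), via hydroxy ester 22 (not isolated)
Conditions: LiBH(s-Bu)3 (1.3 equiv), THF, −78 °C; then AcOH (3 equiv), −78 °C to rt; no peroxide work-up
Reagents that add atoms: none
Why: The bulky hydride should attack the 2,6-diequatorially substituted cyclohexanone from the equatorial direction, giving the axial C11 alkoxide cis to both ethyl and the C12 arm, which closes the cis-fused γ-lactone.

Step 13
Reactants: 23 (9R,10R,11R,12S)-lactone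
Product: 25 (9R,10R,11R,12R)-α-methylene lactone (exocyclic CH2 on C13), via formyl lactone sodium enolate 24 (not isolated)
Conditions: NaH (1.5 equiv), HCO2Et (3 equiv), THF, 0 °C to rt; then (CH2O)n (5 equiv), THF, reflux
Reagents that add atoms: formaldehyde (from paraformaldehyde), C=O
Why: α-Formylation, then aldol addition to formaldehyde, formyl transfer and loss of formate is a known α-methylenation of γ-lactones and avoids iminium reagents that would aminomethylate the free pyrrole α-position.

Step 14
Reactants: 25 (9R,10R,11R,12R)-α-methylene lactone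
Product: 26 (9R,10R,11R,12S,13S)-tetracyclic lactone (13-methyl on the concave face; C3–H)
Conditions: H2 (1 atm), RhCl(PPh3)3 (5 mol %), benzene/EtOH 1:1, rt
Reagents that add atoms: none
Why: Homogeneous hydrogenation should add H2 to the exocyclic alkene from the convex face of the cis-fused lactone (the face of H11 and H12), placing H13 cis to H12 and the methyl cis to C1 (13S) without isomerisation to the butenolide.

Step 15
Reactants: 27 (S)-2-methylsuccinic acid
Product: 28 (S)-3-methyloxolane-2,5-dione ((S)-methylsuccinic anhydride)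
Conditions: AcCl (3 equiv), reflux; evaporation
Reagents that add atoms: none
Why: Cyclodehydration of the 1,4-diacid; the stereocentre is not enolised.

Step 16
Reactants: 26 (9R,10R,11R,12S,13S)-tetracyclic lactone; 28 (S)-methylsuccinic anhydride (1.3 equiv)
Product: 29 (20S)-keto acid (C3–C(=O)–CH2–CH(CH3)–CO2H)
Conditions: AlCl3 (2.5 equiv), CH2Cl2, −10 to 0 °C; cold dilute HCl work-up
Reagents that add atoms: none
Why: Friedel–Crafts acylation at the only free pyrrole α-position (C3), the arene attacking the less hindered CH2-flanked carbonyl of the anhydride, as arenes do with methylsuccinic anhydride.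

Step 17
Reactants: 29 (20S)-keto acid
Product: 31 target CNP0232452.1 (9R,10R,11R,12S,13S,18R,20S), via hydroxy acid 30 (not isolated)
Conditions: RuCl[(R,R)-TsDPEN](p-cymene) (2 mol %), HCO2H/Et3N 5:2, 40 °C
Reagents that add atoms: none
Why: Asymmetric transfer hydrogenation of the heteroaryl ketone under catalyst control should give the (18R)-carbinol, which lactonises in the medium with retention to the 18,20-trans lactone, as known for γ-aryl γ-keto acids.

**Compound list**

1 | 7-methoxy-3,4,5,6-tetrahydro-2H-azepine | COC1=NCCCCC1 | starting material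
2 | 2,2-dimethyl-1,3-dioxane-4,6-dione | CC1(C)OC(=O)CC(=O)O1 | starting material
3 | 5-(azepan-2-ylidene)-2,2-dimethyl-1,3-dioxane-4,6-dione | CC1(C)OC(=O)C(=C2CCCCCN2)C(=O)O1 | intermediate
4 | ethyl (2Z)-2-(azepan-2-ylidene)acetate | CCOC(=O)/C=C1/CCCCCN1 | intermediate
5 | chloroacetaldehyde | ClCC=O | starting material
6 | ethyl 6,7,8,9-tetrahydro-5H-pyrrolo[1,2-a]azepine-1-carboxylate | CCOC(=O)c1ccn2CCCCCc12 | intermediate
7 | (6,7,8,9-tetrahydro-5H-pyrrolo[1,2-a]azepin-1-yl)methanol | OCc1ccn2CCCCCc12 | intermediate
8 | 6,7,8,9-tetrahydro-5H-pyrrolo[1,2-a]azepine-1-carbaldehyde | O=Cc1ccn2CCCCCc12 | intermediate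
9 | (triphenylphosphoranylidene)acetaldehyde | O=CC=P(c1ccccc1)(c1ccccc1)c1ccccc1 | starting material
10 | (2E)-3-(6,7,8,9-tetrahydro-5H-pyrrolo[1,2-a]azepin-1-yl)prop-2-enal | O=C/C=C/c1ccn2CCCCCc12 | intermediate
11 | propanal | CCC=O | starting material
12 | nitromethane | C[N+](=O)[O-] | starting material
13 | 1-nitrobutan-2-ol (racemic) | CCC(O)C[N+](=O)[O-] | intermediate
14 | 1-nitrobutan-2-yl methanesulfonate (not isolated) | CCC(OS(C)(=O)=O)C[N+](=O)[O-] | intermediate
15 | (E)-1-nitrobut-1-ene | CC/C=C/[N+](=O)[O-] | intermediate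
16 | trienamine of 10 with the (R)-amine catalyst (pyrrole-2,3-quinodimethane; not isolated) | C[Si](C)(C)OC(c1ccccc1)(c1ccccc1)[C@H]1CCCN1/C=C/C=C1\C=CN2CCCCC=C12 | intermediate
17 | (9R,10S,11R,12R)-nitro aldehyde | CC[C@@H]1[C@@H]([N+](=O)[O-])[C@H](CC=O)c2ccn3c2[C@@H]1CCCC3 | intermediate
18 | (9R,10S,11R,12R)-nitro methyl ester | CC[C@@H]1[C@@H]([N+](=O)[O-])[C@H](CC(=O)OC)c2ccn3c2[C@@H]1CCCC3 | intermediate
19 | sodium nitronate of 18 (9R,10S,12R; not isolated) | CC[C@@H]1C(=[N+]([O-])[O-])[C@H](CC(=O)OC)c2ccn3c2[C@@H]1CCCC3.[Na+] | intermediate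
20 | (9R,10S,12R)-keto ester, kinetic (not isolated) | CC[C@@H]1C(=O)[C@H](CC(=O)OC)c2ccn3c2[C@@H]1CCCC3 | intermediate
21 | (9R,10R,12S)-keto ester | CC[C@H]1C(=O)[C@@H](CC(=O)OC)c2ccn3c2[C@@H]1CCCC3 | intermediate
22 | (9R,10R,11R,12S)-hydroxy ester (formed as lithium alkoxide; not isolated) | CC[C@H]1[C@@H](O)[C@@H](CC(=O)OC)c2ccn3c2[C@@H]1CCCC3 | intermediate
23 | (9R,10R,11R,12S)-lactone, C13 a CH2 group | CC[C@H]1[C@H]2OC(=O)C[C@H]2c2ccn3c2[C@@H]1CCCC3 | intermediate
24 | sodium enolate of the 13-formyl lactone (not isolated) | CC[C@H]1[C@H]2OC(=O)C(=C[O-])[C@H]2c2ccn3c2[C@@H]1CCCC3.[Na+] | intermediate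
25 | (9R,10R,11R,12R)-α-methylene lactone | CC[C@H]1[C@H]2OC(=O)C(=C)[C@H]2c2ccn3c2[C@@H]1CCCC3 | intermediate
26 | (9R,10R,11R,12S,13S)-tetracyclic lactone | CC[C@H]1[C@H]2OC(=O)[C@@H](C)[C@H]2c2ccn3c2[C@@H]1CCCC3 | intermediate
27 | (S)-2-methylsuccinic acid | OC(=O)C[C@H](C)C(=O)O | starting material
28 | (S)-3-methyloxolane-2,5-dione | C[C@H]1CC(=O)OC1=O | intermediate
29 | (20S)-keto acid | CC[C@H]1[C@H]2OC(=O)[C@@H](C)[C@H]2c2cc(C(=O)C[C@H](C)C(=O)O)n3c2[C@@H]1CCCC3 | intermediate
30 | (18R,20S)-hydroxy acid (not isolated) | CC[C@H]1[C@H]2OC(=O)[C@@H](C)[C@H]2c2cc([C@H](O)C[C@H](C)C(=O)O)n3c2[C@@H]1CCCC3 | intermediate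
31 | CNP0232452.1 | CC[C@H]1[C@H]2OC(=O)[C@@H](C)[C@H]2c2cc([C@H]3C[C@H](C)C(=O)O3)n3c2[C@@H]1CCCC3 | target

**Totals**

Total step count: 17
Longest linear sequence: 14 steps (steps 1–6, 9–14, 16, 17)

**Steps most likely to fail**

1. Step 9. The process at risk is facial discrimination: the shielding group of the catalyst is far from the reacting C9, which here is a ring CH2 and therefore a substituted diene terminus, so enantiocontrol at C9 may be poor and ε-deprotonation slow. The fallback replaces catalyst control by resolution; it sets out from 10 and 15 and returns at 18. With pyrrolidine/PhCO2H as achiral catalyst the cycloaddition should give the racemic nitro aldehyde F1. Oxidative esterification as in step 10 gives the racemic nitro ester F2, and LiOH in THF/H2O the racemic nitro acid F3. Crystallisation with 1-phenylethylamine should give the 1-phenylethylammonium salt of the (9R)-acid F4 (the amine is used as whichever enantiomer makes this salt the less soluble one). Acidification gives the (9R)-nitro acid F5, and Me3SiCHN2/MeOH re-forms 18.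

2. Step 12. The process at risk is stereochemical relay: the C12 epimer ratio reached in step 11 may be unfavourable (the C13 arm may prefer the pseudoaxial position next to the pyrrole), or hydride may arrive from the axial direction, giving hydroxy esters that cannot close the cis-lactone or that close to the 11,12-bis-epimer. The fallback sets C11 and C12 together by hydrogenation; it sets out from 21 and returns at 23. LiOH gives the keto acid F6 (either C12 epimer). Ac2O/NaOAc at 90 °C gives the enol lactone F7 (C11=C12, conjugated with the pyrrole, C12 stereocentre erased). H2 over Pd/C in EtOAc should add syn to the face opposite the C10 ethyl group, giving H11 and H12 cis and O11 cis to ethyl, which is 23.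

3. Step 17. The processes at risk are low reactivity of the vinylogous-amide carbonyl and loss of configuration at C18 by acid-promoted ionisation of the pyrrol-2-yl carbinol or lactone in HCO2H. The fallback builds C18 by catalyst-controlled C–C bond formation; it sets out from 26 and returns at 31. POCl3/DMF formylation of 26 at C3 gives the 3-carbaldehyde F8. Commercial methyl (R)-3-bromo-2-methylpropanoate (BrC[C@H](C)C(=O)OC) with NaI in acetone gives methyl (R)-3-iodo-2-methylpropanoate F9, and Et2Zn with catalytic CuI gives bis[(2R)-3-methoxy-2-methyl-3-oxopropyl]zinc F10. Addition of F10 to F8 with Ti(Oi-Pr)4 and (1S,2S)-1,2-bis(trifluoromethanesulfonamido)cyclohexane (10 mol %) in toluene at −20 °C should give the (18R,20S)-hydroxy ester F11. Pyridinium p-toluenesulfonate in CH2Cl2 closes the lactone to 31.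

**Further compounds**

F1 | step 9 | racemic nitro aldehyde (relative configuration of 17, both enantiomers) | CC[C@@H]1[C@@H]([N+](=O)[O-])[C@H](CC=O)c2ccn3c2[C@@H]1CCCC3.CC[C@H]1[C@H]([N+](=O)[O-])[C@@H](CC=O)c2ccn3c2[C@H]1CCCC3
F2 | step 9 | racemic nitro methyl ester (relative configuration of 18, both enantiomers) | CC[C@@H]1[C@@H]([N+](=O)[O-])[C@H](CC(=O)OC)c2ccn3c2[C@@H]1CCCC3.CC[C@H]1[C@H]([N+](=O)[O-])[C@@H](CC(=O)OC)c2ccn3c2[C@H]1CCCC3
F3 | step 9 | racemic nitro acid (both enantiomers) | CC[C@@H]1[C@@H]([N+](=O)[O-])[C@H](CC(=O)O)c2ccn3c2[C@@H]1CCCC3.CC[C@H]1[C@H]([N+](=O)[O-])[C@@H](CC(=O)O)c2ccn3c2[C@H]1CCCC3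
F4 | step 9 | 1-phenylethylammonium salt of the (9R,10S,11R,12R)-nitro acid (single amine enantiomer, drawn without its configuration) | CC[C@@H]1[C@@H]([N+](=O)[O-])[C@H](CC(=O)[O-])c2ccn3c2[C@@H]1CCCC3.CC([NH3+])c1ccccc1
F5 | step 9 | (9R,10S,11R,12R)-nitro acid | CC[C@@H]1[C@@H]([N+](=O)[O-])[C@H](CC(=O)O)c2ccn3c2[C@@H]1CCCC3
F6 | step 12 | (9R,10R)-keto acid, C12 either epimer | CC[C@H]1C(=O)C(CC(=O)O)c2ccn3c2[C@@H]1CCCC3
F7 | step 12 | (9R,10R)-enol lactone (C11=C12) | CC[C@H]1C2=C(CC(=O)O2)c2ccn3c2[C@@H]1CCCC3
F8 | step 17 | 3-carbaldehyde of 26 | CC[C@H]1[C@H]2OC(=O)[C@@H](C)[C@H]2c2cc(C=O)n3c2[C@@H]1CCCC3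
F9 | step 17 | methyl (R)-3-iodo-2-methylpropanoate | COC(=O)[C@@H](C)CI
F10 | step 17 | bis[(2R)-3-methoxy-2-methyl-3-oxopropyl]zinc | COC(=O)[C@@H](C)C[Zn]C[C@H](C)C(=O)OC
F11 | step 17 | (18R,20S)-hydroxy methyl ester | CC[C@H]1[C@H]2OC(=O)[C@@H](C)[C@H]2c2cc([C@H](O)C[C@H](C)C(=O)OC)n3c2[C@@H]1CCCC3
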